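**Retrosynthetic overview**

1. Target ⇒ tetraol (three acetates go on last) ⇒ seco C7 aldehyde / C6 (Z)-vinyl iodide. A Nozaki–Hiyama–Kishi coupling closes the ten-membered ring and the new C7 alkoxide closes the γ-lactone.
2. C8 carbinol and C17–C19 ⇒ Felkin-controlled propanoate enolate addition to a C8 ketone whose C7 is a dithiane carbon.
3. Key bond C9–C10 (with C9, C10 and the C11=C12 alkene) ⇒ Ireland–Claisen [3,3] rearrangement of a C12 allylic glycolate, chirality passing from C12–O to C10.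
4. C12 allylic alcohol ⇒ (S)-carvone by anti boron aldol (C1–C2 bond, C2), C-methylation (quaternary C1), epoxidation, Criegee rearrangement (isopropenyl → C14–OAc) and Wharton transposition.
5. Ring order: cyclohexene (bought as carvone) → ten-membered carbocycle → γ-lactone (same operation). Every stereocentre is relayed from the single stereocentre of (S)-carvone.

Assumption and convention: the target is taken exactly as the given SMILES (1S,2S,7S,8S,9S,10S,14S,17R; 5Z). Briarane locants are used for all intermediates: six-membered ring C1, C10–C14; ten-membered ring C1–C10; lactone C7–O–C19(=O)–C17–C8; methyls C15 (on C1), C16 (on C5), C18 (on C17), C20 (on C11).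

**Route**

Step 1
Reactants: 1 2-(2-bromoethyl)-1,3-dioxolane; 2 propyne
Product: 5 2-[(3Z)-4-iodo-3-methylbut-3-en-1-yl]-1,3-dioxolane, via Grignard reagent 3 (not isolated), via alkenylcopper 4 (not isolated)
Conditions: Mg, THF, 25 °C; CuBr·SMe2, Et2O/Me2S, −45 °C; propyne, −25 °C; I2, THF, −50 → 0 °C
Reagents that add atoms: iodine, II
Why: Normant carbocupration: the alkylcopper adds syn across propyne with copper at the terminal carbon, so iodinolysis with retention gives the Z iodoalkene (chain and iodine cis).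

Step 2
Reactants: 5 2-[(3Z)-4-iodo-3-methylbut-3-en-1-yl]-1,3-dioxolane
Product: 6 (4Z)-5-iodo-4-methylpent-4-enal
Conditions: 2 M aq. HCl, THF, 25 °C
Reagents that add atoms: water, O
Why: Acid-catalysed acetal hydrolysis unmasks the aldehyde without touching the iodoalkene.

Step 3
Reactants: 7 (S)-(+)-carvone; 6 (4Z)-5-iodo-4-methylpent-4-enal
Product: 9 anti-aldol adduct (5S,6S)-6-[(1S,4Z)-1-hydroxy-5-iodo-4-methylpent-4-en-1-yl]-2-methyl-5-(prop-1-en-2-yl)cyclohex-2-en-1-one, via boron enolate 8 (not isolated)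
Conditions: Cy2BCl, Et3N, Et2O, −78 → 0 °C; 6, −78 → −20 °C; H2O2, MeOH, pH 7 buffer, 0 °C
Reagents that add atoms: none
Why: Boron aldol reaction through a Zimmerman–Traxler chair: the ring-locked E enolborinate gives the anti adduct and the aldehyde approaches the enolate face opposite the isopropenyl group, which together set C2 as S (the C1 methine is reset in step 5).

Step 4
Reactants: 9 anti-aldol adduct
Product: 10 C2 tert-butyldimethylsilyl ether of 9
Conditions: TBSOTf, 2,6-lutidine, CH2Cl2, −78 °C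
Reagents that add atoms: tert-butyldimethylsilyl trifluoromethanesulfonate, CC(C)(C)[Si](C)(C)OS(=O)(=O)C(F)(F)F
Why: Silylation of the secondary carbinol blocks retro-aldol cleavage and beta-elimination in the base steps that follow.

Step 5
Reactants: 10 C2 silyl ether
Product: 12 C1-methylated enone (C15 methyl trans to the isopropenyl group; C2 chain cis), via lithium enolate 11 (not isolated)
Conditions: LiN(iPr)2, THF, −78 °C; MeI, DMPU, −78 → −20 °C
Reagents that add atoms: iodomethane, CI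
Why: Kinetic alpha-prime enolate alkylation: iodomethane enters anti to the neighbouring isopropenyl group, so the new methyl is trans to it and the C2 chain ends up cis, which sets quaternary C1.

Step 6
Reactants: 12 C1-methylated enone
Product: 13 11,12-epoxy ketone (epoxide trans to the isopropenyl group)
Conditions: 30% H2O2, NaOH (cat.), MeOH, 0 °C
Reagents that add atoms: hydrogen peroxide, OO
Why: Weitz–Scheffer nucleophilic epoxidation: hydroperoxide adds to C12 on the ring face opposite both the isopropenyl group and the C2 chain, giving the epoxide trans to them.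

Step 7
Reactants: 13 11,12-epoxy ketone
Product: 16 C14 acetoxy epoxy ketone, via methoxy hydroperoxide 14 (not isolated), via peroxyacetate 15 (not isolated)
Conditions: O3, CH2Cl2/MeOH, −78 °C (Sudan Red 7B end point); Ac2O, Et3N, DMAP (cat.), CH2Cl2, 0 → 40 °C
Reagents that add atoms: ozone, [O-][O+]=O; methanol, CO
Why: Ozonolysis of the only electron-rich alkene (the iodoalkene is deactivated) in methanol, then Criegee rearrangement of the peroxyacetate, in which C14 migrates from carbon to oxygen with retention to give the acetate (its acetyl carbons are the former isopropenyl carbons).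

Step 8
Reactants: 16 C14 acetoxy epoxy ketone
Product: 18 transposed allylic alcohol (C12–OH trans to C14–OAc; C10=C11), via epoxy hydrazone 17 (not isolated)
Conditions: N2H4·H2O, AcOH (cat.), MeOH, 0 → 25 °C
Reagents that add atoms: none
Why: Wharton transposition: the epoxy hydrazone collapses with loss of N2 to the 1,3-transposed allylic alcohol, the C12–O bond being retained so the hydroxyl stays trans to the C14 acetate.

Step 9
Reactants: 18 transposed allylic alcohol; 19 (tert-butyldimethylsilyloxy)acetic acid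
Product: 20 C12 (tert-butyldimethylsilyloxy)acetate ester
Conditions: EDC·HCl, DMAP, CH2Cl2, 0 → 25 °C
Reagents that add atoms: none
Why: Steglich esterification of the allylic alcohol installs the two-carbon C8–C9 unit for the rearrangement without touching a stereocentre.

Step 10
Reactants: 20 C12 glycolate ester
Product: 23 C8 methyl ester with (9S)-silyloxy and (10S)-H and a C11=C12 alkene, via bis(silyl ketene acetal) 21 (not isolated), via carboxylic acid 22 (not isolated)
Conditions: LiN(iPr)2 (3 equiv), TMSCl/Et3N, THF, −78 → 50 °C; 1 M HCl; TMSCHN2, PhMe/MeOH, 0 °C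
Reagents that add atoms: (trimethylsilyl)diazomethane, C[Si](C)(C)C=[N+]=[N-]
Why: Ireland–Claisen [3,3]-sigmatropic rearrangement: the ketene acetal is transferred suprafacially from the C12 oxygen to the same face of C10 (C10 S by 1,3-chirality transfer) through the boat-like transition state usual for cyclohexenyl Z-ketene acetals (the E isomer through a chair gives the same result), which sets C9 as S; TMSCHN2 then esterifies the acid.

Step 11
Reactants: 23 C8 methyl ester; 24 1,3-dithiane
Product: 26 2-acyl-1,3-dithiane (C8 ketone; C7 is the dithiane carbon; free C14–OH), via 2-lithio-1,3-dithiane 25 (not isolated)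
Conditions: n-BuLi, THF, −30 °C (24, 5 equiv); then 23, −78 → −20 °C; aq. NH4Cl
Reagents that add atoms: none
Why: Corey–Seebach acylation: the dithiane anion displaces methoxide and the ketone formed is protected as its enolate from a second addition, while the excess reagent also removes the C14 acetate (restored in step 16).

Step 12
Reactants: 26 2-acyl-1,3-dithiane; 27 ethyl propanoate
Product: 30 (8R)-tertiary alcohol ethyl ester (C17 epimers), via lithium enolate 28 (not isolated), via dichlorocerium enolate 29 (not isolated)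
Conditions: LiN(iPr)2, THF, −78 °C; CeCl3, −78 °C; then 26, −78 °C; aq. NH4Cl
Reagents that add atoms: none
Why: Aldol addition of a weakly basic cerium ester enolate to the enolisable ketone under Felkin–Anh control by the non-chelating C9 silyl ether sets C8 as R; C17 forms as a mixture that is equilibrated in step 14.

Step 13
Reactants: 30 (8R)-tertiary alcohol ethyl ester
Product: 31 C7 aldehyde
Conditions: MeI, CaCO3, MeCN/H2O (9:1), 45 °C
Reagents that add atoms: water, O
Why: Alkylative hydrolysis of the dithioacetal releases the C7 aldehyde under near-neutral conditions that leave the silyl ethers, ester and iodoalkene intact.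

Step 14
Reactants: 31 C7 aldehyde
Product: 34 ten-membered lactone 2,9-bis(tert-butyldimethylsilyl) ether, via alkenylchromium species 32 (not isolated), via macrocyclic hydroxy ester 33 (not isolated)
Conditions: CrCl2 (10 equiv), NiCl2 (2 mol%), DMSO/THF, 25 °C, 0.003 M; aqueous work-up; DBU, CH2Cl2, 25 °C
Reagents that add atoms: none
Why: Intramolecular Nozaki–Hiyama–Kishi coupling closes the ten-membered ring with retention of the Z alkene, the C9-tethered alkenylchromium reaching the aldehyde from the C9 face (Felkin-consistent) to set C7 as S; DBU then closes the gamma-lactone and equilibrates C17 to the R epimer with its methyl trans to C9.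

Step 15
Reactants: 34 ten-membered lactone bis(silyl) ether
Product: 35 tetraol (2,9,14-tri-O-deacetyl target)
Conditions: HF·pyridine, pyridine, THF, 0 → 40 °C
Reagents that add atoms: none
Why: Fluoride-mediated desilylation frees the C2 and C9 hydroxyls without opening the lactone.

Step 16
Reactants: 35 tetraol
Product: 36 CNP0187165.2
Conditions: Ac2O, pyridine, DMAP (cat.), CH2Cl2, 0 → 25 °C
Reagents that add atoms: acetic anhydride, CC(=O)OC(C)=O
Why: DMAP-catalysed acetylation esterifies the three secondary hydroxyls while the hindered tertiary C8 hydroxyl stays free.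

**Compound list**

1 | 2-(2-bromoethyl)-1,3-dioxolane | BrCCC1OCCO1 | starting material
2 | propyne | CC#C | starting material
3 | [2-(1,3-dioxolan-2-yl)ethyl]magnesium bromide | Br[Mg]CCC1OCCO1 | intermediate
4 | (Z)-[4-(1,3-dioxolan-2-yl)-2-methylbut-1-en-1-yl]copper (MgBr2 not shown) | [Cu]/C=C(/C)CCC1OCCO1 | intermediate
5 | 2-[(3Z)-4-iodo-3-methylbut-3-en-1-yl]-1,3-dioxolane | I/C=C(/C)CCC1OCCO1 | intermediate
6 | (4Z)-5-iodo-4-methylpent-4-enal | O=CCC/C(C)=C\I | intermediate
7 | (S)-(+)-carvone | CC(=C)[C@H]1CC=C(C)C(=O)C1 | starting material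
8 | O-dicyclohexylboryl dienolate of carvone (C1=C10 enolate) | CC(=C)[C@H]1CC=C(C)C(OB(C2CCCCC2)C2CCCCC2)=C1 | intermediate
9 | anti-aldol adduct: carvone with a (1S,4Z)-1-hydroxy-5-iodo-4-methylpent-4-enyl chain at C1, trans to the isopropenyl group | CC(=C)[C@H]1CC=C(C)C(=O)[C@@H]1[C@@H](O)CC/C(C)=C\I | intermediate
10 | C2 tert-butyldimethylsilyl ether of 9 | CC(=C)[C@H]1CC=C(C)C(=O)[C@@H]1[C@@H](O[Si](C)(C)C(C)(C)C)CC/C(C)=C\I | intermediate
11 | lithium enolate of 10 (C1=C10–OLi) | CC(=C)[C@H]1CC=C(C)C(O[Li])=C1[C@@H](O[Si](C)(C)C(C)(C)C)CC/C(C)=C\I | intermediate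
12 | C1-methylated enone: C15 methyl trans, C2 chain cis to the isopropenyl group | CC(=C)[C@H]1CC=C(C)C(=O)[C@@]1(C)[C@@H](O[Si](C)(C)C(C)(C)C)CC/C(C)=C\I | intermediate
13 | 11,12-epoxy ketone, epoxide oxygen trans to the isopropenyl group | CC(=C)[C@H]1C[C@@H]2O[C@]2(C)C(=O)[C@@]1(C)[C@@H](O[Si](C)(C)C(C)(C)C)CC/C(C)=C\I | intermediate
14 | C14 (1-hydroperoxy-1-methoxyethyl) epoxy ketone (epimers at the peroxyketal carbon) | COC(C)(OO)[C@H]1C[C@@H]2O[C@]2(C)C(=O)[C@@]1(C)[C@@H](O[Si](C)(C)C(C)(C)C)CC/C(C)=C\I | intermediate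
15 | peroxyacetate of 14 | COC(C)(OOC(C)=O)[C@H]1C[C@@H]2O[C@]2(C)C(=O)[C@@]1(C)[C@@H](O[Si](C)(C)C(C)(C)C)CC/C(C)=C\I | intermediate
16 | C14 acetoxy epoxy ketone (OAc in place of isopropenyl, retention) | CC(=O)O[C@H]1C[C@@H]2O[C@]2(C)C(=O)[C@@]1(C)[C@@H](O[Si](C)(C)C(C)(C)C)CC/C(C)=C\I | intermediate
17 | C10 hydrazone of 16 | CC(=O)O[C@H]1C[C@@H]2O[C@]2(C)C(=NN)[C@@]1(C)[C@@H](O[Si](C)(C)C(C)(C)C)CC/C(C)=C\I | intermediate
18 | allylic alcohol: C12–OH trans to C14–OAc, C10=C11 alkene | CC(=O)O[C@H]1C[C@H](O)C(C)=C[C@@]1(C)[C@@H](O[Si](C)(C)C(C)(C)C)CC/C(C)=C\I | intermediate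
19 | (tert-butyldimethylsilyloxy)acetic acid | CC(C)(C)[Si](C)(C)OCC(=O)O | starting material
20 | C12 (tert-butyldimethylsilyloxy)acetate ester of 18 | CC(=O)O[C@H]1C[C@H](OC(=O)CO[Si](C)(C)C(C)(C)C)C(C)=C[C@@]1(C)[C@@H](O[Si](C)(C)C(C)(C)C)CC/C(C)=C\I | intermediate
21 | bis(trimethylsilyl ketene acetal) of 20 (glycolate and acetate esters both O-silylated; glycolate C=C geometry not defined) | C=C(O[Si](C)(C)C)O[C@H]1C[C@H](OC(O[Si](C)(C)C)=CO[Si](C)(C)C(C)(C)C)C(C)=C[C@@]1(C)[C@@H](O[Si](C)(C)C(C)(C)C)CC/C(C)=C\I | intermediate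
22 | C8 carboxylic acid: (9S)-OTBS, (10S)-H, C11=C12 | CC(=O)O[C@H]1CC=C(C)[C@H]([C@H](O[Si](C)(C)C(C)(C)C)C(=O)O)[C@@]1(C)[C@@H](O[Si](C)(C)C(C)(C)C)CC/C(C)=C\I | intermediate
23 | methyl ester of 22 | CC(=O)O[C@H]1CC=C(C)[C@H]([C@H](O[Si](C)(C)C(C)(C)C)C(=O)OC)[C@@]1(C)[C@@H](O[Si](C)(C)C(C)(C)C)CC/C(C)=C\I | intermediate
24 | 1,3-dithiane | C1CSCSC1 | starting material
25 | 2-lithio-1,3-dithiane | [Li]C1SCCCS1 | intermediate
26 | C8 ketone carrying a 1,3-dithian-2-yl group (C7), C14–OH free | O[C@H]1CC=C(C)[C@H]([C@H](O[Si](C)(C)C(C)(C)C)C(=O)C2SCCCS2)[C@@]1(C)[C@@H](O[Si](C)(C)C(C)(C)C)CC/C(C)=C\I | intermediate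
27 | ethyl propanoate | CCOC(=O)CC | starting material
28 | lithium (E)-enolate of ethyl propanoate | C/C=C(/O[Li])OCC | intermediate
29 | dichlorocerium enolate of ethyl propanoate | C/C=C(/O[Ce](Cl)Cl)OCC | intermediate
30 | (8R)-tertiary alcohol with the C17–C19 ethyl propanoate unit (C17 epimers), C7 dithiane | O[C@H]1CC=C(C)[C@H]([C@H](O[Si](C)(C)C(C)(C)C)[C@](O)(C(C)C(=O)OCC)C2SCCCS2)[C@@]1(C)[C@@H](O[Si](C)(C)C(C)(C)C)CC/C(C)=C\I | intermediate
31 | C7 aldehyde from 30 | O[C@H]1CC=C(C)[C@H]([C@H](O[Si](C)(C)C(C)(C)C)[C@](O)(C(C)C(=O)OCC)C=O)[C@@]1(C)[C@@H](O[Si](C)(C)C(C)(C)C)CC/C(C)=C\I | intermediate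
32 | alkenylchromium dichloride from 31 (C6–Cr) | O[C@H]1CC=C(C)[C@H]([C@H](O[Si](C)(C)C(C)(C)C)[C@](O)(C(C)C(=O)OCC)C=O)[C@@]1(C)[C@@H](O[Si](C)(C)C(C)(C)C)CC/C(C)=C\[Cr](Cl)Cl | intermediate
33 | macrocyclic hydroxy ester: C6–C7 bond closed, (7S)-OH, 5Z | O[C@H]1CC=C(C)[C@@H]2[C@H](O[Si](C)(C)C(C)(C)C)[C@](O)(C(C)C(=O)OCC)[C@@H](O)/C=C(/C)CC[C@H](O[Si](C)(C)C(C)(C)C)[C@@]12C | intermediate
34 | 18,7-lactone, 2,9-bis(TBS) ether, 8- and 14-OH free, (17R) | O[C@H]1CC=C(C)[C@@H]2[C@H](O[Si](C)(C)C(C)(C)C)[C@@]3(O)[C@H](/C=C(/C)CC[C@H](O[Si](C)(C)C(C)(C)C)[C@@]12C)OC(=O)[C@@H]3C | intermediate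
35 | tetraol (2,9,14-tri-O-deacetyl target) | O[C@H]1CC=C(C)[C@@H]2[C@H](O)[C@@]3(O)[C@H](/C=C(/C)CC[C@H](O)[C@@]12C)OC(=O)[C@@H]3C | intermediate
36 | CNP0187165.2 | CC(=O)O[C@H]1CC=C(C)[C@@H]2[C@H](OC(C)=O)[C@@]3(O)[C@H](/C=C(/C)CC[C@H](OC(C)=O)[C@@]12C)OC(=O)[C@@H]3C | target

**Step count and risks**

Total steps: 16. Longest linear sequence: 16 steps (1 → 36; 14 steps from (S)-carvone 7).

The three steps most likely to fail:

Step 8 (Wharton transposition). The C10 ketone sits between a quaternary carbon and a fully substituted epoxide carbon, so hydrazone formation may stall. The fallback sets out from 16. NaBH4 in MeOH at 0 °C reduces the ketone to the epoxy alcohol F1 (either C10 epimer serves). MsCl/Et3N gives the epoxy mesylate F2. Cp2TiCl (from Cp2TiCl2 and Zn in THF) opens the epoxide by single-electron transfer to the tertiary C11 radical, which is reduced again and expels the mesylate. This gives the C10=C11 alkene and the C12 alkoxide, so the route is rejoined at 18.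

Step 10 (Ireland–Claisen rearrangement). The new bond forms next to quaternary C1, and the C9 configuration depends on the boat/chair preference. The fallback sets out from 18. Rh2(OAc)4-catalysed O–H insertion of methyl diazoacetate gives the allyloxyacetate F3. LiN(SiMe3)2 in THF (−78 → −20 °C) triggers an ester-enolate [2,3]-Wittig rearrangement. This also delivers carbon to the C12–O face of C10, but with the ester group exo it should give the 9-epi hydroxy ester F4. Mitsunobu inversion with chloroacetic acid (PPh3, DIAD) gives the chloroacetate F5. Thiourea/NaHCO3 removes the chloroacetyl group beside the C14 acetate to give the (9S)-hydroxy ester F6. TBSOTf/2,6-lutidine then returns to the route at 23.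

Step 14 (Nozaki–Hiyama–Kishi macrocyclisation). It must form a trans-fused (Z)-cyclodecene next to a quaternary carbinol. The fallback sets out from 31 and closes the ring at C5=C6 instead. TMSOTf/2,6-lutidine caps the C8 and C14 hydroxyls as the bis(trimethylsilyl) ether F7. CH2=CHMgBr in THF at −78 °C adds to the alpha-silyloxy aldehyde in the Felkin–Anh sense (7S), and DBU closes the lactone to give the vinyl lactone F8. Pd(PPh3)4/Bu3SnH removes the vinylic iodine to give the diene F9. The second-generation Grubbs catalyst (toluene, 80 °C, high dilution) then closes the ring by metathesis to the silylated macrolactone F10. The HF·pyridine conditions of step 15 remove all silyl groups and rejoin the route at 35.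

**Further compounds**

F1 | step 8 | epoxy alcohol (C10–OH, either epimer) from 16 | CC(=O)O[C@H]1C[C@@H]2O[C@]2(C)C(O)[C@@]1(C)[C@@H](O[Si](C)(C)C(C)(C)C)CC/C(C)=C\I
F2 | step 8 | C10 methanesulfonate of F1 | CC(=O)O[C@H]1C[C@@H]2O[C@]2(C)C(OS(C)(=O)=O)[C@@]1(C)[C@@H](O[Si](C)(C)C(C)(C)C)CC/C(C)=C\I
F3 | step 10 | C12 O-(methoxycarbonylmethyl) ether of 18 | CC(=O)O[C@H]1C[C@H](OCC(=O)OC)C(C)=C[C@@]1(C)[C@@H](O[Si](C)(C)C(C)(C)C)CC/C(C)=C\I
F4 | step 10 | 9-epi (9R) alpha-hydroxy methyl ester | CC(=O)O[C@H]1CC=C(C)[C@H]([C@@H](O)C(=O)OC)[C@@]1(C)[C@@H](O[Si](C)(C)C(C)(C)C)CC/C(C)=C\I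
F5 | step 10 | (9S) chloroacetate methyl ester | CC(=O)O[C@H]1CC=C(C)[C@H]([C@H](OC(=O)CCl)C(=O)OC)[C@@]1(C)[C@@H](O[Si](C)(C)C(C)(C)C)CC/C(C)=C\I
F6 | step 10 | (9S) alpha-hydroxy methyl ester | CC(=O)O[C@H]1CC=C(C)[C@H]([C@H](O)C(=O)OC)[C@@]1(C)[C@@H](O[Si](C)(C)C(C)(C)C)CC/C(C)=C\I
F7 | step 14 | 8,14-bis(trimethylsilyl) ether of aldehyde 31 | C[Si](C)(C)O[C@H]1CC=C(C)[C@H]([C@H](O[Si](C)(C)C(C)(C)C)[C@](O[Si](C)(C)C)(C(C)C(=O)OCC)C=O)[C@@]1(C)[C@@H](O[Si](C)(C)C(C)(C)C)CC/C(C)=C\I
F8 | step 14 | C7-vinyl gamma-lactone, iodoalkene intact | C[Si](C)(C)O[C@H]1CC=C(C)[C@H]([C@H](O[Si](C)(C)C(C)(C)C)[C@@]2(O[Si](C)(C)C)[C@H](C=C)OC(=O)[C@@H]2C)[C@@]1(C)[C@@H](O[Si](C)(C)C(C)(C)C)CC/C(C)=C\I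
F9 | step 14 | deiodinated diene (C5 isopropenyl-type terminus, C7 vinyl) | C[Si](C)(C)O[C@H]1CC=C(C)[C@H]([C@H](O[Si](C)(C)C(C)(C)C)[C@@]2(O[Si](C)(C)C)[C@H](C=C)OC(=O)[C@@H]2C)[C@@]1(C)[C@@H](O[Si](C)(C)C(C)(C)C)CCC(C)=C
F10 | step 14 | 8,14-bis(trimethylsilyl) ether of 34 | C[Si](C)(C)O[C@H]1CC=C(C)[C@@H]2[C@H](O[Si](C)(C)C(C)(C)C)[C@@]3(O[Si](C)(C)C)[C@H](/C=C(/C)CC[C@H](O[Si](C)(C)C(C)(C)C)[C@@]12C)OC(=O)[C@@H]3C
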